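**Retrosynthetic overview**
1. Target 21 ⇐ Mitsunobu angeloylation with inversion at C2 of the 2β,4α-diol lactone 19; the lactone C8–O bond comes from exo reduction of a C8 ketone onto the C12 ester.
2. Key step: the C5–O–C11 ether bridge and the C11 quaternary centre ⇐ bicyclic enone/β-diketone ketal 13, by a carbonyl oxa-Michael closure relayed into a 1,2-methyl shift (C–O bond-forming cascade).
3. Ring B ⇐ intramolecular Claisen acylation (C7–C8), after joining C6–C7 by alkylating bromo-enone 10 with 3,3-dimethoxybutan-2-one.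
4. Ring A ⇐ copper bis(oxazoline) Mukaiyama aldol of a methyl-ketone enol silane with butane-2,3-dione (C3–C4, sets C4), then aldol condensation (C1–C5).
5. C10 ⇐ desymmetrisation of 3-methylglutaric anhydride. Ring order: ring A, ring B, tetrahydrofuran bridge, lactone.

Assumption: the SMILES fixes the absolute configuration; guaiane numbering is used for ring positions (C1–C5 ring A, C5–C10 plus C1 ring B, C11–C13 the propanoate unit on C7, C14 on C10, C15 on C4), with β the face that carries the C5–O–C11 bridge.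

This route is a paper proposal; no step has been run, and selectivities are argued by analogy.

**Step 1**
Reactants: 1 3-methylglutaric anhydride
Product: 2 (3S)-5-methoxy-3-methyl-5-oxopentanoic acid
Conditions: (DHQ)2AQN or (DHQD)2AQN (30 mol %; the pseudo-enantiomer that gives the 3S half-ester), MeOH, Et2O, −40 °C
Reagents that add atoms: methanol CO
Why: Cinchona-alkaloid-catalysed desymmetrising methanolysis of the prochiral anhydride opens one enantiotopic carbonyl and sets the C10 methyl stereocentre (3S here).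

**Step 2**
Reactants: 2 (3S)-5-methoxy-3-methyl-5-oxopentanoic acid
Product: 4 methyl (3S)-3-methyl-5-oxohexanoate, via acid chloride 3 (not isolated)
Conditions: (COCl)2, DMF (cat.), CH2Cl2, 0 to 23 °C; then MeMgBr, Fe(acac)3 (3 mol %), THF, −78 °C
Reagents that add atoms: methylmagnesium bromide C[Mg]Br
Why: Iron-catalysed acylation of the Grignard reagent by the acid chloride is faster than attack on the methyl ester or on the product ketone, and the β-stereocentre is not touched.

**Step 3**
Reactants: 4 methyl (3S)-3-methyl-5-oxohexanoate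
Product: 5 methyl (3S)-3-methyl-5-[(triethylsilyl)oxy]hex-5-enoate
Conditions: LiN(iPr)2, Et3SiCl (internal quench), THF, −78 °C
Reagents that add atoms: chlorotriethylsilane CC[Si](Cl)(CC)CC
Why: Kinetic enolate formation occurs at the ketone methyl group (less hindered than the β-branched methylene, more acidic than the ester α-position) and O-silylation gives the terminal enol silane.

**Step 4**
Reactants: 5 methyl (3S)-3-methyl-5-[(triethylsilyl)oxy]hex-5-enoate; 6 butane-2,3-dione
Product: 7 methyl (3S,7R)-3,7-dimethyl-5,8-dioxo-7-[(triethylsilyl)oxy]nonanoate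
Conditions: Cu(OTf)2 (10 mol %), (R,R)-tBu-box (11 mol %; enantiomer chosen by analogy with pyruvate additions to give 7R), 6 (3 equiv), THF, −78 °C; non-aqueous work-up
Reagents that add atoms: none
Why: Evans-type Mukaiyama aldol addition, in which the 1,2-diketone chelates the copper bis(oxazoline) Lewis acid and the enol silane attacks one enantioface, sets the C4 carbinol (7R here) with silyl transfer to the new tertiary oxygen.

**Step 5**
Reactants: 7 methyl (3S,7R)-3,7-dimethyl-5,8-dioxo-7-[(triethylsilyl)oxy]nonanoate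
Product: 9 methyl (3R)-3-[(3R)-2,3-dimethyl-5-oxo-3-[(triethylsilyl)oxy]cyclopent-1-en-1-yl]butanoate, via cyclic aldol 8 (not isolated)
Conditions: NaOMe (0.3 equiv), MeOH, 0 to 23 °C
Reagents that add atoms: none
Why: Intramolecular aldol condensation of the 1,4-diketone (the cyclisation mode of the benzil–acetone and jasmone syntheses) adds the C1 enolate to the activated C5 ketone and E1cB loss of water gives the tetrasubstituted enone of ring A, while the silyl ether blocks retro-aldol at C4.

**Step 6**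
Reactants: 9 methyl (3R)-3-[(3R)-2,3-dimethyl-5-oxo-3-[(triethylsilyl)oxy]cyclopent-1-en-1-yl]butanoate
Product: 10 methyl (3R)-3-[(3R)-2-(bromomethyl)-3-methyl-5-oxo-3-[(triethylsilyl)oxy]cyclopent-1-en-1-yl]butanoate
Conditions: NBS (1.05 equiv), AIBN (5 mol %), PhCF3, 80 °C
Reagents that add atoms: N-bromosuccinimide O=C1CCC(=O)N1Br
Why: Wohl–Ziegler allylic bromination removes hydrogen from the methyl on the enone β-carbon, whose radical is delocalised onto the carbonyl, as expected for 2-alkyl-3-methylcyclopentenones.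

**Step 7**
Reactants: 10 methyl (3R)-3-[(3R)-2-(bromomethyl)-3-methyl-5-oxo-3-[(triethylsilyl)oxy]cyclopent-1-en-1-yl]butanoate; 11 3,3-dimethoxybutan-2-one
Product: 12 methyl (3R)-3-[(3R)-2-(4,4-dimethoxy-3-oxopentyl)-3-methyl-5-oxo-3-[(triethylsilyl)oxy]cyclopent-1-en-1-yl]butanoate
Conditions: 11, LiN(iPr)2, THF, −78 °C; then 10, −78 to −30 °C
Reagents that add atoms: none
Why: The lithium enolate of 11 (one enolisable position only) displaces the primary, doubly activated allylic bromide by SN2 alkylation, forming the C6–C7 bond.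

**Step 8**
Reactants: 12 methyl (3R)-3-[(3R)-2-(4,4-dimethoxy-3-oxopentyl)-3-methyl-5-oxo-3-[(triethylsilyl)oxy]cyclopent-1-en-1-yl]butanoate
Product: 13 (3R,8R)-5-(2,2-dimethoxypropanoyl)-3,8-dimethyl-3-[(triethylsilyl)oxy]-2,3,4,5,7,8-hexahydroazulene-1,6-dione (keto/enol mixture at azulene C5)
Conditions: LiN(SiMe3)2 (2.2 equiv), THF, −78 to 0 °C; aqueous NH4Cl
Reagents that add atoms: none
Why: Intramolecular Claisen (Dieckmann-type) acylation of the C7 ketone enolate by the methyl ester closes seven-membered ring B and is driven by irreversible β-diketonate formation, competing aldol additions being reversible and closure from C3 being excluded by Bredt's rule.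

**Step 9**
Reactants: 13 (3R,8R)-5-(2,2-dimethoxypropanoyl)-3,8-dimethyl-3-[(triethylsilyl)oxy]-2,3,4,5,7,8-hexahydroazulene-1,6-dione
Product: 16 methyl 5β,11-epoxy-2,8-dioxo-4α-[(triethylsilyl)oxy]-1αH,7αH,10βH-guaian-12-oate (11-methyl exo), via oxocarbenium ion 14 (not isolated), via dimethoxycarbenium ion 15 (not isolated)
Conditions: Sc(OTf)3 (10 mol %), H2O (1.1 equiv), MeNO2, 0 to 23 °C
Reagents that add atoms: water O
Why: Proposed new method: Sc(OTf)3 activates the ring A enone, the C11 carbonyl oxygen of the keto tautomer (C7 epimers equilibrate through the enol) adds to C5 from the β face, anti to the C4 silyloxy and C10 methyl groups, closing the five-membered ether as oxocarbenium ion 14, the methyl of the adjacent ketal carbon then migrates on the convex face to give dialkoxycarbenium ion 15 (driven by ester formation), and water protonates C1 from the exo face and collapses 15 to the methyl ester, so the step forms the key C5–O bond and sets C5, C1, C7 and C11; the closest known reactions are the acid-promoted α-ketol and type 3 semipinacol rearrangements of α-oxygenated ketals, the benzilic ester rearrangement and Prins–pinacol cascades, none of which has been triggered by a carbonyl oxa-Michael addition.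

**Step 10**
Reactants: 16 methyl 5β,11-epoxy-2,8-dioxo-4α-[(triethylsilyl)oxy]-1αH,7αH,10βH-guaian-12-oate
Product: 19 5β,11-epoxy-2β,4α-dihydroxy-1αH,7αH,8αH,10βH-guaian-12,8-olide, via hydroxy ester 17 (not isolated), via silyl lactone 18 (not isolated)
Conditions: LiBH(sBu)3 (2.3 equiv), THF, −78 to −20 °C; then 1 M HCl, MeOH, 23 °C
Reagents that add atoms: none
Why: Substrate-controlled hydride reduction from the exo (α) faces puts the C8 alkoxide on the β face, where it lactonises onto the endo ester (sets C8, closes the lactone), gives the 2β-alcohol (hydride anti to C10 and to the axial C5–O bond), and the acidic work-up removes the silyl ether.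

**Step 11**
Reactants: 19 5β,11-epoxy-2β,4α-dihydroxy-1αH,7αH,8αH,10βH-guaian-12,8-olide; 20 angelic acid
Product: 21 2α-angeloyloxy-5β,11-epoxy-4α-hydroxy-1αH,7αH,8αH,10βH-guaian-12,8-olide (CNP0293659.1)
Conditions: PPh3, diisopropyl azodicarboxylate, toluene, 0 to 23 °C
Reagents that add atoms: none
Why: Mitsunobu esterification inverts C2 by SN2 attack of angelate on the alkoxyphosphonium ion to give the 2α-ester, the tertiary C4 alcohol being unreactive and no nucleophilic base being present to isomerise angelate to tiglate.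

**Compound list**
1 | 3-methylglutaric anhydride | CC1CC(=O)OC(=O)C1 | starting material
2 | (3S)-5-methoxy-3-methyl-5-oxopentanoic acid | OC(=O)C[C@H](C)CC(=O)OC | intermediate
3 | methyl (3R)-5-chloro-3-methyl-5-oxopentanoate (acid chloride; not isolated) | ClC(=O)C[C@H](C)CC(=O)OC | intermediate
4 | methyl (3S)-3-methyl-5-oxohexanoate | CC(=O)C[C@H](C)CC(=O)OC | intermediate
5 | methyl (3S)-3-methyl-5-[(triethylsilyl)oxy]hex-5-enoate | C=C(O[Si](CC)(CC)CC)C[C@H](C)CC(=O)OC | intermediate
6 | butane-2,3-dione | CC(=O)C(C)=O | starting material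
7 | methyl (3S,7R)-3,7-dimethyl-5,8-dioxo-7-[(triethylsilyl)oxy]nonanoate | CC(=O)[C@](C)(O[Si](CC)(CC)CC)CC(=O)C[C@H](C)CC(=O)OC | intermediate
8 | cyclic aldol, methyl (3R)-3-[(3R)-2-hydroxy-2,3-dimethyl-5-oxo-3-[(triethylsilyl)oxy]cyclopentyl]butanoate (ring C1 and C2 unassigned; not isolated) | CC1(O)C([C@H](C)CC(=O)OC)C(=O)C[C@@]1(C)O[Si](CC)(CC)CC | intermediate
9 | methyl (3R)-3-[(3R)-2,3-dimethyl-5-oxo-3-[(triethylsilyl)oxy]cyclopent-1-en-1-yl]butanoate | CC1=C([C@H](C)CC(=O)OC)C(=O)C[C@@]1(C)O[Si](CC)(CC)CC | intermediate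
10 | methyl (3R)-3-[(3R)-2-(bromomethyl)-3-methyl-5-oxo-3-[(triethylsilyl)oxy]cyclopent-1-en-1-yl]butanoate | BrCC1=C([C@H](C)CC(=O)OC)C(=O)C[C@@]1(C)O[Si](CC)(CC)CC | intermediate
11 | 3,3-dimethoxybutan-2-one | CC(=O)C(C)(OC)OC | starting material
12 | methyl (3R)-3-[(3R)-2-(4,4-dimethoxy-3-oxopentyl)-3-methyl-5-oxo-3-[(triethylsilyl)oxy]cyclopent-1-en-1-yl]butanoate | CC(OC)(OC)C(=O)CCC1=C([C@H](C)CC(=O)OC)C(=O)C[C@@]1(C)O[Si](CC)(CC)CC | intermediate
13 | (3R,8R)-5-(2,2-dimethoxypropanoyl)-3,8-dimethyl-3-[(triethylsilyl)oxy]-2,3,4,5,7,8-hexahydroazulene-1,6-dione (azulene C5 epimers, enolised) | CC(OC)(OC)C(=O)C1CC2=C([C@H](C)CC1=O)C(=O)C[C@@]2(C)O[Si](CC)(CC)CC | intermediate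
14 | cyclic oxocarbenium ion after ether closure (C5–O formed, C11=O+; not isolated) | O=C1C[C@@](C)(O[Si](CC)(CC)CC)[C@@]23C[C@@H](C(=O)C[C@@H](C)[C@H]12)C(C(C)(OC)OC)=[O+]3 | intermediate
15 | dimethoxycarbenium ion after 1,2-methyl shift (not isolated) | O=C1C[C@@](C)(O[Si](CC)(CC)CC)[C@@]23C[C@@H](C(=O)C[C@@H](C)[C@H]12)[C@@](C)(C(OC)=[O+]C)O3 | intermediate
16 | methyl 5β,11-epoxy-2,8-dioxo-4α-[(triethylsilyl)oxy]-1αH,7αH,10βH-guaian-12-oate (11-methyl exo, ester towards C8) | O=C1C[C@@](C)(O[Si](CC)(CC)CC)[C@@]23C[C@@H](C(=O)C[C@@H](C)[C@H]12)[C@@](C)(C(=O)OC)O3 | intermediate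
17 | methyl 5β,11-epoxy-2β,8β-dihydroxy-4α-[(triethylsilyl)oxy]-1αH,7αH,10βH-guaian-12-oate (not isolated) | O[C@@H]1C[C@@](C)(O[Si](CC)(CC)CC)[C@@]23C[C@@H]([C@H](O)C[C@@H](C)[C@H]12)[C@@](C)(C(=O)OC)O3 | intermediate
18 | 5β,11-epoxy-2β-hydroxy-4α-[(triethylsilyl)oxy]-1αH,7αH,8αH,10βH-guaian-12,8-olide (not isolated) | O[C@@H]1C[C@@](C)(O[Si](CC)(CC)CC)[C@@]23C[C@H]4[C@@H](C[C@@H](C)[C@H]12)OC(=O)[C@@]4(C)O3 | intermediate
19 | 5β,11-epoxy-2β,4α-dihydroxy-1αH,7αH,8αH,10βH-guaian-12,8-olide | O[C@@H]1C[C@@](C)(O)[C@@]23C[C@H]4[C@@H](C[C@@H](C)[C@H]12)OC(=O)[C@@]4(C)O3 | intermediate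
20 | angelic acid, (Z)-2-methylbut-2-enoic acid | C/C=C(/C)C(=O)O | starting material
21 | 2α-angeloyloxy-5β,11-epoxy-4α-hydroxy-1αH,7αH,8αH,10βH-guaian-12,8-olide (CNP0293659.1) | C/C=C(/C)C(=O)O[C@H]1C[C@@](C)(O)[C@@]23C[C@H]4[C@@H](C[C@@H](C)[C@H]12)OC(=O)[C@@]4(C)O3 | target

**Totals**
Total step count: 11. Longest linear sequence: 11 steps (from 1).

**Three steps most likely to fail**

Step 9 (the proposed new cascade). The ether closure may stay reversible, the methyl may migrate on the wrong face, or the ketal may simply hydrolyse. The fallback uses known chemistry, sets out from 13 and comes back at 16. CeCl3·7H2O and NaI in MeCN remove the dimethyl ketal to give the free 1,2-diketone (3R,8R)-3,8-dimethyl-5-(2-oxopropanoyl)-3-[(triethylsilyl)oxy]-2,3,4,5,7,8-hexahydroazulene-1,6-dione F2. Mg(OMe)2 in MeOH then effects the classical benzilic ester rearrangement to the tertiary α-hydroxy ester methyl 2-[(3R,8R)-3,8-dimethyl-1,6-dioxo-3-[(triethylsilyl)oxy]-1,2,3,4,5,6,7,8-octahydroazulen-5-yl]-2-hydroxypropanoate F3. DBU in toluene closes the ether by base-mediated oxa-Michael addition to give 16. In this variant C11 is not enforced, so the epimers must be separated; only the one with the ester towards C8 lactonises in step 10.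

Step 6 (radical bromination). The tertiary allylic C10–H may compete with the C6 methyl. The fallback sets out from 9 and comes back at 10. SeO2 (0.5 equiv) with tBuOOH in CH2Cl2 hydroxylates the methyl group by the ene/[2,3] pathway (methyl is preferred over methine by the usual site rules) to give the allylic alcohol methyl (3R)-3-[(3R)-2-(hydroxymethyl)-3-methyl-5-oxo-3-[(triethylsilyl)oxy]cyclopent-1-en-1-yl]butanoate F1. An Appel reaction (CBr4, PPh3) then gives 10.

Step 11 (Mitsunobu). The secondary alcohol is hindered, and the angelate may isomerise to the tiglate. The fallback sets out from 19 and comes back at 21. MsCl and Et3N at −20 °C convert only the secondary alcohol into the mesylate 5β,11-epoxy-4α-hydroxy-2β-(methanesulfonyloxy)-1αH,7αH,8αH,10βH-guaian-12,8-olide F4. Caesium angelate (from 20 and Cs2CO3) with 18-crown-6 in toluene at 80 °C then displaces it with inversion to give 21.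

**Further compounds**
F1 | step 6 | methyl (3R)-3-[(3R)-2-(hydroxymethyl)-3-methyl-5-oxo-3-[(triethylsilyl)oxy]cyclopent-1-en-1-yl]butanoate | OCC1=C([C@H](C)CC(=O)OC)C(=O)C[C@@]1(C)O[Si](CC)(CC)CC
F2 | step 9 | (3R,8R)-3,8-dimethyl-5-(2-oxopropanoyl)-3-[(triethylsilyl)oxy]-2,3,4,5,7,8-hexahydroazulene-1,6-dione | CC(=O)C(=O)C1CC2=C([C@H](C)CC1=O)C(=O)C[C@@]2(C)O[Si](CC)(CC)CC
F3 | step 9 | methyl 2-[(3R,8R)-3,8-dimethyl-1,6-dioxo-3-[(triethylsilyl)oxy]-1,2,3,4,5,6,7,8-octahydroazulen-5-yl]-2-hydroxypropanoate | COC(=O)C(C)(O)C1CC2=C([C@H](C)CC1=O)C(=O)C[C@@]2(C)O[Si](CC)(CC)CC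
F4 | step 11 | 5β,11-epoxy-4α-hydroxy-2β-(methanesulfonyloxy)-1αH,7αH,8αH,10βH-guaian-12,8-olide | CS(=O)(=O)O[C@@H]1C[C@@](C)(O)[C@@]23C[C@H]4[C@@H](C[C@@H](C)[C@H]12)OC(=O)[C@@]4(C)O3
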